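**Retrosynthetic overview**
1. The acid is released last from its methyl ester. The C30 chain (C1 = CO2H to C17 = CH2OH) is cut once, at C8(sp2)–C9(sp3). This gives an (E)-alkenyl iodide (C1–C8 with the furan) and the N-acyloxyphthalimide of a hydroxy acid (C9–C17 plus one sacrificial carboxyl carbon).
2. Both carbons are electrophilic. They are joined by a nickel-electrocatalytic decarboxylative alkenylation (cathodic radical generation, like-polarity union), run with the OH free and with C5 and all other alkenes already in place.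
3. Enabling feature: C8 is the methyl-bearing sp2 carbon of the C7=C8 alkene and can hold iodine trans to C6. C9 is an unbranched CH2 at the head of the homoallyl array C9–C10–C11=C12, that is, the α-carbon of a γ,δ-unsaturated acid. The furan ring and the C2 enoate lie far from both.
4. Iodide half: (R)-carvone supplies C5. Epoxidation and Eschenmoser–Tanabe fragmentation open its six-membered ring to a but-2-ynyl arm (to the 7E iodoalkene by hydrozirconation) and an acetaldehyde arm (to the 2Z enoate by phosphonate alkylation and Still–Gennari olefination with 3-(furan-3-yl)propanal).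
5. Ester half: nerol supplies the 11Z alkene, ozonolysis/Still–Gennari olefination sets 15Z, and an acetate enolate adds C9 and the carboxyl carbon. No ring is formed anywhere: the furan ring is bought and the carvone ring is only opened.

Key step: step 16

Remark: read from the SMILES, the target is (2Z,5R,7E,11Z,15Z)-2-[3-(furan-3-yl)propylidene]-17-hydroxy-8,12,16-trimethyl-5-(prop-1-en-2-yl)heptadeca-7,11,15-trienoic acid; this numbering is used throughout.

**Route**

Step 1
Reactants: 1 nerol, (2Z)-3,7-dimethylocta-2,6-dien-1-ol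
Product: 2 neryl chloride, (2Z)-1-chloro-3,7-dimethylocta-2,6-diene
Conditions: PPh3, CCl4, reflux
Reagents that add atoms: carbon tetrachloride, ClC(Cl)(Cl)Cl
Why: Appel chlorination, in which chloride displaces the oxyphosphonium ion by SN2 under neutral conditions, should give the primary allylic chloride without allylic transposition and with the Z alkene intact.

Step 2
Reactants: 2 neryl chloride
Product: 4 (4Z)-6-chloro-4-methylhex-4-enal, via secondary ozonide 3 (not isolated)
Conditions: O3 (1 equiv, Sudan Red 7B end point), CH2Cl2, −78 °C; then PPh3, −78 °C to rt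
Reagents that add atoms: ozone, [O-][O+]=O
Why: Chemoselective Criegee ozonolysis: the isopropylidene alkene is the more electron-rich one because the other alkene is deactivated by the allylic C–Cl bond, so one equivalent of ozone and reduction of ozonide 3 should stop at aldehyde 4.

Step 3
Reactants: 4 (4Z)-6-chloro-4-methylhex-4-enal; 5 ethyl 2-[bis(2,2,2-trifluoroethoxy)phosphoryl]propanoate
Product: 7 ethyl (2Z,6Z)-8-chloro-2,6-dimethylocta-2,6-dienoate, via potassium phosphonate anion 6 (not isolated)
Conditions: 5, KN(SiMe3)2, 18-crown-6, THF, −78 °C; then 4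
Reagents that add atoms: none
Why: Still–Gennari olefination: the kinetic adduct of the electron-poor phosphonate anion 6 collapses fast and irreversibly, which should set the new trisubstituted alkene as Z (ester cis to the chain), and at −78 °C carbonyl addition outruns alkylation by the allylic chloride.

Step 4
Reactants: 7 ethyl (2Z,6Z)-8-chloro-2,6-dimethylocta-2,6-dienoate
Product: 8 (2Z,6Z)-8-chloro-2,6-dimethylocta-2,6-dien-1-ol
Conditions: iBu2AlH (2.3 equiv), CH2Cl2, −78 °C; aq. potassium sodium tartrate
Reagents that add atoms: none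
Why: 1,2-Reduction of an enoate by iBu2AlH, a reagent that leaves allylic chlorides and alkene geometry untouched at −78 °C.

Step 5
Reactants: 8 (2Z,6Z)-8-chloro-2,6-dimethylocta-2,6-dien-1-ol; 9 ethyl acetate
Product: 11 ethyl (4Z,8Z)-10-hydroxy-5,9-dimethyldeca-4,8-dienoate, via lithium enolate 10 (not isolated)
Conditions: 9, LiN(iPr)2 (3.2 equiv each), THF–DMPU, −78 °C; then 8, −78 to −30 °C; aq. NH4Cl
Reagents that add atoms: none
Why: Ester enolate alkylation by SN2 at the primary prenyl-type allylic chloride with retention of the Z geometry; the first equivalent of 10 only deprotonates the hydroxyl group, and any O-acylated by-product would be cleaved again in step 6.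

Step 6
Reactants: 11 ethyl (4Z,8Z)-10-hydroxy-5,9-dimethyldeca-4,8-dienoate
Product: 12 (4Z,8Z)-10-hydroxy-5,9-dimethyldeca-4,8-dienoic acid
Conditions: LiOH·H2O, THF/MeOH/H2O, rt; then 1 M HCl to pH 4, 0 °C
Reagents that add atoms: lithium hydroxide, [Li+].[OH-]
Why: Saponification of an unhindered ethyl ester, which touches neither alkene nor the allylic alcohol.

Step 7
Reactants: 12 (4Z,8Z)-10-hydroxy-5,9-dimethyldeca-4,8-dienoic acid
Product: 13 1,3-dioxoisoindolin-2-yl (4Z,8Z)-10-hydroxy-5,9-dimethyldeca-4,8-dienoate (redox-active ester)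
Conditions: N-hydroxyphthalimide, N,N'-diisopropylcarbodiimide, CH2Cl2, 0 °C to rt, no DMAP
Reagents that add atoms: N-hydroxyphthalimide, O=C1c2ccccc2C(=O)N1O
Why: Carbodiimide (Steglich-type) esterification run without acyl-transfer catalyst, so that the acidic N–OH of N-hydroxyphthalimide outcompetes the neutral primary alcohol for the O-acylisourea.

Step 8
Reactants: 14 furan-3-carbaldehyde; 15 (triphenylphosphoranylidene)acetaldehyde
Product: 16 (2E)-3-(furan-3-yl)prop-2-enal
Conditions: toluene, 80 °C
Reagents that add atoms: none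
Why: Wittig reaction of a stabilised ylide, which should give the E enal.

Step 9
Reactants: 16 (2E)-3-(furan-3-yl)prop-2-enal
Product: 17 3-(furan-3-yl)propanal
Conditions: Hantzsch ester (diethyl 2,6-dimethyl-1,4-dihydropyridine-3,5-dicarboxylate, 1.1 equiv), dibenzylammonium trifluoroacetate (10 mol %), THF, rt
Reagents that add atoms: none
Why: Iminium-catalysed transfer hydrogenation with a Hantzsch ester reduces only the conjugated C=C bond and spares the aldehyde and the furan ring.

Step 10
Reactants: 18 (R)-(−)-carvone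
Product: 19 (1R,4R,6R)-1-methyl-4-(prop-1-en-2-yl)-7-oxabicyclo[4.1.0]heptan-2-one
Conditions: 30% H2O2, NaOH (cat.), MeOH, 0 °C
Reagents that add atoms: hydrogen peroxide, OO
Why: Weitz–Scheffer nucleophilic epoxidation attacks only the enone alkene, from the face anti to the isopropenyl group, and the two new centres are erased again in step 11.

Step 11
Reactants: 19 (1R,4R,6R)-1-methyl-4-(prop-1-en-2-yl)-7-oxabicyclo[4.1.0]heptan-2-one
Product: 21 (3S)-3-(prop-1-en-2-yl)hept-5-ynal, via epoxy tosylhydrazone 20 (not isolated)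
Conditions: TsNHNH2, AcOH–CH2Cl2 (1:1), −20 °C to rt
Reagents that add atoms: none
Why: Eschenmoser–Tanabe fragmentation: hydrazone 20 opens the epoxide and then loses N2 and sulfinate, cleaving the ring bond between the former α- and β-carbons to give the methyl alkyne and the aldehyde while the C5 centre (not involved and not enolisable) is kept.

Step 12
Reactants: 21 (3S)-3-(prop-1-en-2-yl)hept-5-ynal
Product: 23 (3S,5E)-6-iodo-3-(prop-1-en-2-yl)hept-5-en-1-ol, via alkenylzirconocene alkoxide 22 (not isolated)
Conditions: Cp2Zr(H)Cl (2.4 equiv), THF, 0 to 40 °C; then I2 (1.0 equiv), −78 to 0 °C; aq. Na2S2O3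
Reagents that add atoms: iodine, II
Why: Hydrozirconation–iodination: Cp2Zr(H)Cl first reduces the aldehyde to its zirconium alkoxide, then adds syn to the alkyne faster than to the 1,1-disubstituted alkene, the small excess equilibrates zirconium to the less hindered methyl-bearing carbon (the other terminus is isobutyl-like), and iodine cleaves the C–Zr bond with retention to fix the 7E iodoalkene.

Step 13
Reactants: 23 (3S,5E)-6-iodo-3-(prop-1-en-2-yl)hept-5-en-1-ol
Product: 24 (2E,5S)-2,7-diiodo-5-(prop-1-en-2-yl)hept-2-ene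
Conditions: PPh3, imidazole, I2, CH2Cl2, 0 °C
Reagents that add atoms: iodine, II
Why: Appel iodination of the primary alcohol by SN2, neutral conditions that spare the iodoalkene and the isopropenyl group.

Step 14
Reactants: 24 (2E,5S)-2,7-diiodo-5-(prop-1-en-2-yl)hept-2-ene; 25 methyl 2-[bis(2,2,2-trifluoroethoxy)phosphoryl]acetate
Product: 27 methyl (5R,7E)-2-[bis(2,2,2-trifluoroethoxy)phosphoryl]-8-iodo-5-(prop-1-en-2-yl)non-7-enoate (both C2 epimers), via sodium phosphonate anion 26 (not isolated)
Conditions: 25, NaH, DMF, 0 °C; then 24, rt to 45 °C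
Reagents that add atoms: none
Why: Alkylation of the stabilised phosphonoacetate anion 26 by SN2 at the primary C(sp3)–I bond only, the C(sp2)–I bond being inert; the new α-centre forms as a mixture that is erased in step 15.

Step 15
Reactants: 27 methyl (5R,7E)-2-[bis(2,2,2-trifluoroethoxy)phosphoryl]-8-iodo-5-(prop-1-en-2-yl)non-7-enoate; 17 3-(furan-3-yl)propanal
Product: 29 methyl (2Z,5R,7E)-2-[3-(furan-3-yl)propylidene]-8-iodo-5-(prop-1-en-2-yl)non-7-enoate, via potassium phosphonate anion 28 (not isolated)
Conditions: 27, KN(SiMe3)2, 18-crown-6, THF, −78 °C; then 17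
Reagents that add atoms: none
Why: Still–Gennari olefination with an α-alkylated bis(trifluoroethyl) phosphonate, whose fast irreversible elimination from the kinetic adduct should place the ester cis to the furylethyl chain (2Z) without touching the iodoalkene.

Step 16
Reactants: 29 methyl (2Z,5R,7E)-2-[3-(furan-3-yl)propylidene]-8-iodo-5-(prop-1-en-2-yl)non-7-enoate; 13 1,3-dioxoisoindolin-2-yl (4Z,8Z)-10-hydroxy-5,9-dimethyldeca-4,8-dienoate
Product: 31 methyl (2Z,5R,7E,11Z,15Z)-2-[3-(furan-3-yl)propylidene]-17-hydroxy-8,12,16-trimethyl-5-(prop-1-en-2-yl)heptadeca-7,11,15-trienoate, via primary homoallyl radical 30 (not isolated)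
Conditions: 13 (1.5 equiv), NiCl2·6H2O (20 mol %), 2,2'-bipyridine (20 mol %), AgNO3 (0.3 equiv), LiCl, DMF, undivided cell, Mg anode, reticulated vitreous carbon cathode, constant current (about 3 F/mol), rt
Reagents that add atoms: none
Why: Nickel-electrocatalytic decarboxylative alkenylation, a cross-electrophile union of two acceptor carbons: cathodically generated low-valent (bpy)nickel inserts into the C8–I bond of 29 with retention, while single-electron reduction of the phthalimide ester 13 at the silver-coated cathode releases CO2, phthalimide anion and the primary C9 radical 30. Capture of 30 by the alkenylnickel species (divalent to trivalent nickel) and reductive elimination forge C8–C9, and the monovalent nickel left behind is reduced again at the cathode while the Mg anode supplies the electrons. The closest known reaction type is the nickel/silver-electrocatalytic coupling of redox-active esters with alkenyl iodides used to assemble polyene terpenoids, in which homoallylic primary radicals and iodoalkenes leading to trisubstituted alkenes are usual partners. No ring is closed and no stereocentre is made: C5 is a spectator and the 7E geometry is copied from the iodide because oxidative addition and reductive elimination are stereoretentive. Chemoselectivity rests on the substrate: iodine at C8 lies trans to C6, so the alkenylnickel cannot reach the isopropenyl group (a trans-cyclopentene would result), the trisubstituted enoate and the furan ring are poor radical acceptors, and radical 30 has only a reversible 3-exo option and no five- or six-membered closure. The free C17 hydroxyl and the methyl ester are inert at the mild cell potential, so the step should deliver the whole carbon skeleton with all four trisubstituted alkenes in one operation.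

Step 17
Reactants: 31 methyl (2Z,5R,7E,11Z,15Z)-2-[3-(furan-3-yl)propylidene]-17-hydroxy-8,12,16-trimethyl-5-(prop-1-en-2-yl)heptadeca-7,11,15-trienoate
Product: 32 (2Z,5R,7E,11Z,15Z)-2-[3-(furan-3-yl)propylidene]-17-hydroxy-8,12,16-trimethyl-5-(prop-1-en-2-yl)heptadeca-7,11,15-trienoic acid (target)
Conditions: LiOH·H2O (10 equiv), THF/MeOH/H2O, 45 °C; then 1 M HCl to pH 4, 0 °C
Reagents that add atoms: lithium hydroxide, [Li+].[OH-]
Why: Saponification of the hindered Z-enoate with excess LiOH under mild warming, conditions under which α-alkyl Z-enoates keep their geometry and the furan, the alkenes and C5 are inert.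

**Compound list**
1 | nerol, (2Z)-3,7-dimethylocta-2,6-dien-1-ol | OC/C=C(/C)CCC=C(C)C | starting material
2 | neryl chloride, (2Z)-1-chloro-3,7-dimethylocta-2,6-diene | ClC/C=C(/C)CCC=C(C)C | intermediate
3 | 3-[(3Z)-5-chloro-3-methylpent-3-en-1-yl]-5,5-dimethyl-1,2,4-trioxolane (secondary ozonide) | ClC/C=C(/C)CCC1OOC(C)(C)O1 | intermediate
4 | (4Z)-6-chloro-4-methylhex-4-enal | ClC/C=C(/C)CCC=O | intermediate
5 | ethyl 2-[bis(2,2,2-trifluoroethoxy)phosphoryl]propanoate | CCOC(=O)C(C)P(=O)(OCC(F)(F)F)OCC(F)(F)F | starting material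
6 | potassium salt of the carbanion of 5 | [K+].CCOC(=O)[C-](C)P(=O)(OCC(F)(F)F)OCC(F)(F)F | intermediate
7 | ethyl (2Z,6Z)-8-chloro-2,6-dimethylocta-2,6-dienoate | ClC/C=C(/C)CC/C=C(/C)C(=O)OCC | intermediate
8 | (2Z,6Z)-8-chloro-2,6-dimethylocta-2,6-dien-1-ol | ClC/C=C(/C)CC/C=C(/C)CO | intermediate
9 | ethyl acetate | CCOC(C)=O | starting material
10 | lithium enolate of ethyl acetate | [Li+].C=C([O-])OCC | intermediate
11 | ethyl (4Z,8Z)-10-hydroxy-5,9-dimethyldeca-4,8-dienoate | CCOC(=O)CC/C=C(/C)CC/C=C(/C)CO | intermediate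
12 | (4Z,8Z)-10-hydroxy-5,9-dimethyldeca-4,8-dienoic acid | OC(=O)CC/C=C(/C)CC/C=C(/C)CO | intermediate
13 | 1,3-dioxoisoindolin-2-yl (4Z,8Z)-10-hydroxy-5,9-dimethyldeca-4,8-dienoate | O=C(CC/C=C(/C)CC/C=C(/C)CO)ON1C(=O)c2ccccc2C1=O | intermediate
14 | furan-3-carbaldehyde | O=Cc1ccoc1 | starting material
15 | (triphenylphosphoranylidene)acetaldehyde | O=CC=P(c1ccccc1)(c1ccccc1)c1ccccc1 | starting material
16 | (2E)-3-(furan-3-yl)prop-2-enal | O=C/C=C/c1ccoc1 | intermediate
17 | 3-(furan-3-yl)propanal | O=CCCc1ccoc1 | intermediate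
18 | (R)-(−)-carvone | CC1=CC[C@H](CC1=O)C(=C)C | starting material
19 | (1R,4R,6R)-1-methyl-4-(prop-1-en-2-yl)-7-oxabicyclo[4.1.0]heptan-2-one | C=C(C)[C@H]1CC(=O)[C@]2(C)O[C@@H]2C1 | intermediate
20 | p-toluenesulfonylhydrazone of 19 | C=C(C)[C@H]1CC(=NNS(=O)(=O)c3ccc(C)cc3)[C@]2(C)O[C@@H]2C1 | intermediate
21 | (3S)-3-(prop-1-en-2-yl)hept-5-ynal | C=C(C)[C@@H](CC#CC)CC=O | intermediate
22 | (E)-alkenyl(chloro)zirconocene bearing the chlorozirconocene alkoxide of the reduced aldehyde | C=C(C)[C@@H](C/C=C(\C)[Zr](Cl)(C1C=CC=C1)C1C=CC=C1)CCO[Zr](Cl)(C1C=CC=C1)C1C=CC=C1 | intermediate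
23 | (3S,5E)-6-iodo-3-(prop-1-en-2-yl)hept-5-en-1-ol | C=C(C)[C@@H](C/C=C(\C)I)CCO | intermediate
24 | (2E,5S)-2,7-diiodo-5-(prop-1-en-2-yl)hept-2-ene | C=C(C)[C@@H](C/C=C(\C)I)CCI | intermediate
25 | methyl 2-[bis(2,2,2-trifluoroethoxy)phosphoryl]acetate | COC(=O)CP(=O)(OCC(F)(F)F)OCC(F)(F)F | starting material
26 | sodium salt of the carbanion of 25 | [Na+].COC(=O)[CH-]P(=O)(OCC(F)(F)F)OCC(F)(F)F | intermediate
27 | methyl (5R,7E)-2-[bis(2,2,2-trifluoroethoxy)phosphoryl]-8-iodo-5-(prop-1-en-2-yl)non-7-enoate (C2 epimers) | C=C(C)[C@@H](C/C=C(\C)I)CCC(C(=O)OC)P(=O)(OCC(F)(F)F)OCC(F)(F)F | intermediate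
28 | potassium salt of the carbanion of 27 | [K+].C=C(C)[C@@H](C/C=C(\C)I)CC[C-](C(=O)OC)P(=O)(OCC(F)(F)F)OCC(F)(F)F | intermediate
29 | methyl (2Z,5R,7E)-2-[3-(furan-3-yl)propylidene]-8-iodo-5-(prop-1-en-2-yl)non-7-enoate | C=C(C)[C@@H](C/C=C(\C)I)CC/C(=C/CCc1ccoc1)C(=O)OC | intermediate
30 | (3Z,7Z)-9-hydroxy-4,8-dimethylnona-3,7-dien-1-yl radical | [CH2]C/C=C(/C)CC/C=C(/C)CO | intermediate
31 | methyl (2Z,5R,7E,11Z,15Z)-2-[3-(furan-3-yl)propylidene]-17-hydroxy-8,12,16-trimethyl-5-(prop-1-en-2-yl)heptadeca-7,11,15-trienoate | C=C(C)[C@@H](C/C=C(\C)CC/C=C(/C)CC/C=C(/C)CO)CC/C(=C/CCc1ccoc1)C(=O)OC | intermediate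
32 | (2Z,5R,7E,11Z,15Z)-2-[3-(furan-3-yl)propylidene]-17-hydroxy-8,12,16-trimethyl-5-(prop-1-en-2-yl)heptadeca-7,11,15-trienoic acid | C=C(C)[C@@H](C/C=C(\C)CC/C=C(/C)CC/C=C(/C)CO)CC/C(=C/CCc1ccoc1)C(=O)O | target

**Step count**
Total step count: 17
Longest linear sequence: 9 steps (steps 1–7, 16, 17)

**Steps most likely to fail**

1. Step 16.
- What may go wrong: the 11Z geometry erodes through reversible 3-exo closure of radical 30 before nickel captures it. Iodine may be lost reductively from 29. Acyl transfer from 13 to free hydroxyl groups may occur; such esters would in any case be cleaved in step 17.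
- Fallback (two-electron coupling, no radical at C9), setting out from 8: silylation (TBSCl, imidazole, DMF) would give tert-butyl{[(2Z,6Z)-8-chloro-2,6-dimethylocta-2,6-dien-1-yl]oxy}dimethylsilane F1.
- Alkoxide-promoted deborylative alkylation with bis[(pinacolato)boryl]methane (NaOtBu, THF, rt) would introduce C9 as a boron-bound CH2. This would give tert-butyl{[(2Z,6Z)-2,6-dimethyl-9-(4,4,5,5-tetramethyl-1,3,2-dioxaborolan-2-yl)nona-2,6-dien-1-yl]oxy}dimethylsilane F2.
- A B-alkyl Suzuki–Miyaura coupling of F2 with 29 (Pd(OAc)2, RuPhos, KOH, THF/H2O, 70 °C) would form the same C8–C9 bond with retention. This would give methyl (2Z,5R,7E,11Z,15Z)-17-[(tert-butyldimethylsilyl)oxy]-2-[3-(furan-3-yl)propylidene]-8,12,16-trimethyl-5-(prop-1-en-2-yl)heptadeca-7,11,15-trienoate F3.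
- Bu4NF in THF then brings the route back at 31.

2. Step 12.
- What may go wrong: the excess hydride needed for regiochemical equilibration may also hydrozirconate the isopropenyl group. The equilibration may stay incomplete, so that zirconium remains partly on C7. Surplus iodine may cause iodoetherification of the alkoxide onto the isopropenyl group.
- Fallback, setting out from 21: NaBH4 in MeOH would give (3S)-3-(prop-1-en-2-yl)hept-5-yn-1-ol F4.
- Palladium-catalysed syn-hydrostannation (Bu3SnH, Pd2(dba)3, PCy3, THF) ignores unactivated alkenes and favours tin on the less hindered methyl-bearing carbon. After chromatographic removal of the regioisomer it would give (3S,5E)-3-(prop-1-en-2-yl)-6-(tributylstannyl)hept-5-en-1-ol F5.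
- Iododestannylation (I2, 1.0 equiv, CH2Cl2, −78 °C), far faster than any reaction of iodine with the alkenes, comes back to the route at 23.

3. Step 5.
- What may go wrong: enolate 10 may self-condense on warming before it has displaced the allylic chloride. Base-induced 1,4-elimination of HCl to a diene may compete.
- Fallback (soft, thermally stable nucleophile that does not deprotonate the alcohol), setting out from 8: a malonic ester synthesis with dimethyl malonate (NaH, NaI cat., THF–DMF, rt to 50 °C) would give dimethyl 2-[(2Z,6Z)-8-hydroxy-3,7-dimethylocta-2,6-dien-1-yl]propanedioate F6.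
- Saponification (KOH, MeOH/H2O, then acid) would give 2-[(2Z,6Z)-8-hydroxy-3,7-dimethylocta-2,6-dien-1-yl]propanedioic acid F7.
- Decarboxylation in pyridine at 100–110 °C comes back to the route at 12, so that step 6 is skipped.

**Further compounds**
F1 | step 16 | tert-butyl{[(2Z,6Z)-8-chloro-2,6-dimethylocta-2,6-dien-1-yl]oxy}dimethylsilane | ClC/C=C(/C)CC/C=C(/C)CO[Si](C)(C)C(C)(C)C
F2 | step 16 | tert-butyl{[(2Z,6Z)-2,6-dimethyl-9-(4,4,5,5-tetramethyl-1,3,2-dioxaborolan-2-yl)nona-2,6-dien-1-yl]oxy}dimethylsilane | CC1(C)OB(CC/C=C(/C)CC/C=C(/C)CO[Si](C)(C)C(C)(C)C)OC1(C)C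
F3 | step 16 | methyl (2Z,5R,7E,11Z,15Z)-17-[(tert-butyldimethylsilyl)oxy]-2-[3-(furan-3-yl)propylidene]-8,12,16-trimethyl-5-(prop-1-en-2-yl)heptadeca-7,11,15-trienoate | C=C(C)[C@@H](C/C=C(\C)CC/C=C(/C)CC/C=C(/C)CO[Si](C)(C)C(C)(C)C)CC/C(=C/CCc1ccoc1)C(=O)OC
F4 | step 12 | (3S)-3-(prop-1-en-2-yl)hept-5-yn-1-ol | C=C(C)[C@@H](CC#CC)CCO
F5 | step 12 | (3S,5E)-3-(prop-1-en-2-yl)-6-(tributylstannyl)hept-5-en-1-ol | C=C(C)[C@@H](C/C=C(\C)[Sn](CCCC)(CCCC)CCCC)CCO
F6 | step 5 | dimethyl 2-[(2Z,6Z)-8-hydroxy-3,7-dimethylocta-2,6-dien-1-yl]propanedioate | COC(=O)C(C/C=C(/C)CC/C=C(/C)CO)C(=O)OC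
F7 | step 5 | 2-[(2Z,6Z)-8-hydroxy-3,7-dimethylocta-2,6-dien-1-yl]propanedioic acid | OC(=O)C(C/C=C(/C)CC/C=C(/C)CO)C(=O)O
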